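## The problem

Andavadoic acid **19** is a 1,2-dioxolane (ring atoms O1, O2, C3, C4, C5) in which C3 carries a methyl group and the CH2CO2H arm, C5 carries a methyl group and an unbranched 10-phenyldecyl chain, and C4 is a plain CH2. Both stereocentres, C3 (R) and C5 (S), are fully substituted, oxygen-bearing carbons without hydrogen, so neither can be epimerised or corrected later, and the trans relation of arm and chain and the absolute configuration must be set, or sorted out, once the ring exists. The two centres are 1,3-related across C4 and each distinguishes only a methyl group from a primary alkyl group, so one can steer the other only weakly and there is no third stereocentre to lean on. The O–O bond rules out hydrogenation, hydride reagents, organomagnesium or organolithium reagents and low-valent metals after ring formation, so the whole phenyl-terminated chain should be in place before the peroxide is made. Once the arm is an acyl group, O2 sits β to a carbonyl and can be expelled from an enolate; the arm is therefore best carried through ring formation as a protected 2-hydroxyethyl group, and later basic steps on acyl derivatives must be gentle. The feature that opens the structure is that C3 is at the ketone oxidation level and C5 is a tertiary carbon bearing a methyl group. The ring thus divides into a three-atom O1–O2–C3 unit, available as a peroxycarbenium ion, and a two-atom C4=C5 unit, a 1,1-disubstituted alkene whose Markovnikov cation is C5.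

## Retrosynthesis

**19 from 17 (and 14 plus 15).** The last bond cut is not skeletal: it is the acyl–nitrogen bond of imide **17**, which releases **19** (through peroxy acid **18**) and the auxiliary **15**. The ring-forming step chosen below cannot fix absolute configuration, so the enantiomers of the racemic trans acid **14** must be parted. This is done covalently: **14** is joined to enantiopure **15** through mixed anhydride **16**, which turns the two enantiomers into two diastereomeric imides. Imide **17**, the one built on the (3R,5S) acid, is isolated by chromatography. This is preferred to a salt resolution, which depends on the crystallinity of a salt of an oily long-chain acid. It is also preferred to a resolution at the alcohol stage, where C3 would lie one atom farther from the chiral handle. The precursor **14** needs no asymmetric step. The forward reactions must give separable diastereomers and must cleave the imide without enolising it.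

**14 from 12, and 12 from 11.** No skeletal bond is cut here; the arm is taken back from acid **14** through aldehyde **13** to primary alcohol **12** and then to pivalate **11**. With the arm at the alcohol level and two carbons away, no carbonyl sits next to the cationic carbon during ring formation, and nothing on the arm can be enolised while the ring is made. The forward reactions must spare the O–O bond, which points to base-mediated transesterification and a metal-free oxoammonium oxidation.

**11 from 10 and 6.** The ring bonds C3–C4 and O1–C5 are cut together, giving silylperoxy ketal **10** and alkene **6**. The mirror cut (C4–C5 and O2–C3, with the cation on the chain-bearing carbon and alkene **8** as partner) would place the ester arm on the cation formed after C–C bond formation, where the pivalate carbonyl could capture it. Cutting the O–O bond or a single C–O bond would lead to long linear precursors that carry both stereocentres. The chosen cut gives two fragments of 16 and 19 carbons, with no ring and no stereocentre that matters. It asks of the forward reaction Markovnikov attack through the alkene CH2 and capture of the tertiary cation by oxygen faster than loss of a proton. Because the ring closure has little facial bias, it also asks for a purification at this stage that frees trans **11** from cis-configured material, so that every later step handles a single racemate.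

**10 from 9, 8 and 7.** The carbon bearing OMe and OOSiEt3 is a masked ketone. Ketal **10** comes from hydroperoxy ketal **9** by silylation, and **9** from ozonolysis of alkene **8** in methanol, which delivers both oxygens of the peroxide and the methoxy group in one operation. Alkene **8** is the pivalate of commercial alcohol **7**. Perketalisation of the corresponding ketone with hydrogen peroxide is the neighbouring option; it is set aside because it needs concentrated peroxide and tends to give geminal bisperoxides.

**6 from 3 (through 5) and 4; 3 from 1 and 2.** The sp2–sp3 bond C2–C3 of **6** is cut to Grignard reagent **5** and 2-bromopropene **4**. The aryl–alkyl bond of **3** is cut to dibromide **1** and phenylmagnesium bromide **2**. Both are catalysed couplings of Grignard reagents with bromides, and the ten-carbon spacer is bought intact. The forward reactions ask only for mono-substitution of **1** and for a coupling that leaves the terminal alkene where it is.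

## Roads not taken

**Alternative 1: double oxetane opening with hydrogen peroxide.** Both C–O bonds of the ring (O1–C5 and O2–C3) are cut, so that the key step would give the C2-symmetric diol A1 from the bis-oxetane A2. With H2O2 and Me3SiOTf one oxetane would open at its tertiary carbon, and the hydroperoxy group so installed would open the second oxetane in a 5-exo-tet closure.
- Merits: the O–O bond is bought from hydrogen peroxide, and both stereocentres arise by invertive substitution, so the trans relation and the absolute configuration are relayed from A2. On stereocontrol this road is better in principle than the chosen one.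
- Weak points: A2 has two tertiary ether stereocentres that need their own asymmetric synthesis. Substitution at a tertiary oxetane carbon competes with ionisation, which would erode both configurations over two such events. The two identical arms of A1 must then be told apart, one oxidised and the other extended by eight carbons and a phenyl ring next to an existing peroxide. That excludes Grignard-type couplings and hydrogenation and would need olefination, diimide reduction and several protecting-group steps.
- Comparison: the chosen plan installs the whole chain before the peroxide exists, joins two fragments in a known ring-forming reaction and is far shorter. It pays for its lack of stereocontrol with one diastereomer separation and one resolution.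

**Alternative 2: oxidative peroxypalladation.** Only O1–C5 is cut, and the key step would give the alkenyl dioxolane A3 from the unsaturated tertiary hydroperoxide A4. With Pd(OAc)2 and benzoquinone the hydroperoxide would add 5-exo to the substituted end of the trisubstituted alkene, and β-hydride elimination would leave the C1'=C2' double bond.
- Merits: the arm is already an ester, so no late oxidation is needed. The step is catalytic, and C3 could in principle come from an enantioenriched hydroperoxide, which the chosen plan cannot match.
- Weak points: an enantiopure tertiary β-hydroperoxy ester such as A4 is itself hard to make. C5 would be set by 1,3-induction from a centre that distinguishes methyl from CH2CO2Me, so the diastereomer problem remains. Divalent palladium also decomposes hydroperoxides, and formation of a quaternary C–O bond in a dioxolane by this route is thinly precedented. The new alkene would have to be reduced with diimide.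
- Comparison: the chosen plan is no better on the C3/C5 relation, but it is convergent, shorter and uses a ring-forming reaction of established type.

**Alternative 3: O–O bond closed last.** The O1–O2 bond is cut, and the key step would give silyl ether A5 from the 1,3-diol A6. One tertiary hydroxyl would be O-chlorinated with tBuOCl, and the other, as its potassium alkoxide (KH), would displace chloride at oxygen in a 5-exo-tet closure.
- Merits: both stereocentres are tertiary alcohols that can be set by established asymmetric chemistry before any peroxide exists. Absolute and relative configuration would be fully controlled, with no resolution and no diastereomer separation; in this respect it is clearly the better road.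
- Weak points: nucleophilic attack of a tertiary alkoxide on hypochlorite oxygen to give a di-tertiary peroxide would have to be invented. The alkoxide is more likely to attack chlorine, tertiary hypochlorites fragment through alkoxy radicals, and a 1,3-diol mono-alkoxide with a leaving group on the other oxygen can fragment in a retro-aldol sense. A6 would also need a long linear sequence, and the untested step would come at its end.
- Comparison: the chosen plan gives up stereocontrol but uses only reactions of known type, and its losses fall in two separations and not in an unprecedented ring closure.

Key step: step 6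

Remark on the chemistry: andavadoic acid is taken as the (3R,5S) acid, with the CH2CO2H arm and the 10-phenyldecyl chain on opposite faces of the ring. In the ester and alcohol intermediates the same arrangement is named (3S,5S), because the ranking of the substituents at C3 changes.

## Route

Step 1
Reactants: 1 1,10-dibromodecane; 2 phenylmagnesium bromide
Product: 3 (10-bromodecyl)benzene
Conditions: Li2CuCl4 (3 mol %), THF, 0 °C to rt; 1 in threefold excess, recovered by distillation
Reagents that add atoms: none
Why: Copper-catalysed cross-coupling of an aryl Grignard reagent with a primary alkyl bromide; the excess of 1 keeps double arylation low, and 3 should be separable from recovered 1 and the diarylated by-product by vacuum distillation.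

Step 2
Reactants: 3 (10-bromodecyl)benzene; 4 2-bromopropene
Product: 6 2-methyl-12-phenyldodec-1-ene, via (10-phenyldecyl)magnesium bromide 5 (not isolated)
Conditions: Mg, THF, 45 °C; then 4, NiCl2(dppp) (2 mol %), THF, 0 °C to rt
Reagents that add atoms: magnesium, [Mg] (held in intermediate 5 only)
Why: Kumada–Corriu coupling of a primary alkylmagnesium bromide with an alkenyl bromide; the chelating dppp ligand suppresses β-hydride elimination and alkene migration, so the 1,1-disubstituted alkene should be delivered intact.

Step 3
Reactants: 7 3-methylbut-3-en-1-ol
Product: 8 3-methylbut-3-en-1-yl 2,2-dimethylpropanoate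
Conditions: PivCl, Et3N, DMAP (cat.), CH2Cl2, 0 °C to rt
Reagents that add atoms: pivaloyl chloride, CC(C)(C)C(=O)Cl
Why: DMAP-catalysed O-acylation of a primary alcohol; the pivalate is chosen because it should survive ozone, silylation and SnCl4 and is a poor internal nucleophile.

Step 4
Reactants: 8 3-methylbut-3-en-1-yl 2,2-dimethylpropanoate
Product: 9 rac-3-hydroperoxy-3-methoxybutyl 2,2-dimethylpropanoate
Conditions: O3, MeOH/CH2Cl2 (1:3), −78 °C; N2 purge; concentration below 25 °C
Reagents that add atoms: ozone, [O-][O+]=O; methanol, CO
Why: Ozonolysis with solvent capture (Criegee mechanism): the primary ozonide of the 1,1-disubstituted alkene should fragment to formaldehyde and the more substituted carbonyl oxide, which methanol traps as the hydroperoxy ketal; the new centre forms racemic and is erased in step 6.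

Step 5
Reactants: 9 rac-3-hydroperoxy-3-methoxybutyl 2,2-dimethylpropanoate
Product: 10 rac-3-methoxy-3-[(triethylsilyl)peroxy]butyl 2,2-dimethylpropanoate
Conditions: Et3SiCl, imidazole, DMF, 0 °C
Reagents that add atoms: chlorotriethylsilane, CC[Si](Cl)(CC)CC
Why: Silylation of the hydroperoxide OH under mild base; the chlorosilane is not Lewis acidic enough to ionise the ketal, and the silyl group later serves as the leaving group on O1.

Step 6
Reactants: 10 rac-3-methoxy-3-[(triethylsilyl)peroxy]butyl 2,2-dimethylpropanoate; 6 2-methyl-12-phenyldodec-1-ene
Product: 11 rac-2-[(3S,5S)-3,5-dimethyl-5-(10-phenyldecyl)-1,2-dioxolan-3-yl]ethyl 2,2-dimethylpropanoate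
Conditions: SnCl4 (1.1 equiv), CH2Cl2, −78 °C, 10 in 1.5-fold excess; NaHCO3 (aq) quench at −78 °C; chromatography on silica gel, then normal-phase HPLC, trans 11 freed from the cis diastereomer
Reagents that add atoms: none
Why: SnCl4 removes the methoxy group of 10 to give a triethylsilylperoxycarbenium ion at C3; the CH2 terminus of 6 attacks it (bond C3–C4) and leaves a tertiary cation at C5. The silylated oxygen O1 then captures that cation (bond O1–C5), the silyl group leaves with the methoxide as Et3SiOMe, and SnCl4 is formally returned. This is the known SnCl4-mediated annulation of ketone-derived silylperoxy ketals with 1,1-disubstituted alkenes to give 1,2-dioxolanes, applied to two new partners. The ring (O1, O2, C3, C4, C5) closes by oxygen capture of a free planar cation, endo with respect to the former alkene since both alkene carbons end up in the ring; because the electrophile is a cation and not a π bond, no stereoelectronic penalty applies. C3 is set when the alkene adds to either face of the planar, achiral peroxycarbenium ion, so the product is racemic. C5 is set when O1 adds to either face of the C5 cation, and the choice rests only on the steric difference between methyl and CH2 on each centre, so the trans (3S*,5S*) and cis (3R*,5S*) dioxolanes are both expected with at most a small trans bias; trans 11 is therefore isolated chromatographically and assigned by NOE between the C3 and C5 substituents. The step needs regioselectivity and cation capture faster than proton loss or chloride capture; the 1,1-disubstituted alkene, the five-membered reach of O1, the low temperature and an ester kept two carbons from C3 (with the phenyl ring too remote for Friedel–Crafts attack) should secure them.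

Step 7
Reactants: 11 rac-2-[(3S,5S)-3,5-dimethyl-5-(10-phenyldecyl)-1,2-dioxolan-3-yl]ethyl 2,2-dimethylpropanoate
Product: 12 rac-2-[(3S,5S)-3,5-dimethyl-5-(10-phenyldecyl)-1,2-dioxolan-3-yl]ethan-1-ol
Conditions: NaOMe (20 mol %), MeOH, 40 °C
Reagents that add atoms: none
Why: Zemplén-type base-catalysed transesterification; the dioxolane has no hydrogen on C3 or C5 and no carbonyl β to the peroxide, so neither Kornblum–DeLaMare fragmentation nor β-elimination is open, and no stereocentre is touched.

Step 8
Reactants: 12 rac-2-[(3S,5S)-3,5-dimethyl-5-(10-phenyldecyl)-1,2-dioxolan-3-yl]ethan-1-ol
Product: 14 rac-2-[(3R,5S)-3,5-dimethyl-5-(10-phenyldecyl)-1,2-dioxolan-3-yl]acetic acid, via dioxolanylacetaldehyde 13 (not isolated)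
Conditions: TEMPO (20 mol %), PhI(OAc)2 (2.2 equiv), MeCN/H2O (1:1), rt
Reagents that add atoms: water, O
Why: Oxoammonium (TEMPO) oxidation of the primary alcohol to aldehyde 13, whose hydrate is oxidised on to the acid; the conditions are metal-free, non-reducing and nearly neutral, so the O–O bond and the benzylic CH2 should be left alone. No stereocentre is touched; the C3 descriptor changes from S to R only through the change in substituent ranking.

Step 9
Reactants: 14 rac-2-[(3R,5S)-3,5-dimethyl-5-(10-phenyldecyl)-1,2-dioxolan-3-yl]acetic acid; 15 (4S)-4-benzyl-1,3-oxazolidin-2-one
Product: 17 (4S)-4-benzyl-3-{[(3R,5S)-3,5-dimethyl-5-(10-phenyldecyl)-1,2-dioxolan-3-yl]acetyl}-1,3-oxazolidin-2-one, via mixed pivalic anhydride 16 (not isolated)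
Conditions: PivCl, Et3N, THF, −20 °C; then LiCl, 15, −20 °C to rt; chromatography on silica gel, 17 freed from the diastereomeric imide of the (3S,5R) acid
Reagents that add atoms: pivaloyl chloride, CC(C)(C)C(=O)Cl (its acyl group is held in intermediate 16 only)
Why: N-acylation of the oxazolidinone by a mixed anhydride with LiCl activation; no stereocentre is made, and because 14 is racemic the acylation necessarily gives two diastereomeric imides in equal amounts. They differ in the relation between C3 (β to the imide carbonyl) and the benzyl-bearing carbon of the auxiliary and should be separable on silica; 17 is to be identified by X-ray analysis or by the sign of rotation of the acid released from each.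

Step 10
Reactants: 17 (4S)-4-benzyl-3-{[(3R,5S)-3,5-dimethyl-5-(10-phenyldecyl)-1,2-dioxolan-3-yl]acetyl}-1,3-oxazolidin-2-one
Product: 19 andavadoic acid (2-[(3R,5S)-3,5-dimethyl-5-(10-phenyldecyl)-1,2-dioxolan-3-yl]acetic acid), via dioxolanylperoxyacetic acid 18 (not isolated)
Conditions: LiOH, H2O2, THF/H2O (3:1), 0 °C; then Na2SO3 (aq); then 1 M HCl to pH 3
Reagents that add atoms: hydrogen peroxide, OO
Why: Hydroperoxide-mediated cleavage of an N-acyl oxazolidinone: HOO− attacks the exocyclic carbonyl, the peroxy acid 18 is reduced by sulfite, and the auxiliary 15 is recovered. The weakly basic, strongly nucleophilic hydroperoxide at 0 °C should cleave the imide faster than it enolises it, and the di-tertiary ring peroxide is inert to sulfite, so C3 and C5 stay as separated.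

## Compound list

1 | 1,10-dibromodecane | BrCCCCCCCCCCBr | starting material
2 | phenylmagnesium bromide | Br[Mg]c1ccccc1 | starting material
3 | (10-bromodecyl)benzene | BrCCCCCCCCCCc1ccccc1 | intermediate
4 | 2-bromopropene | C=C(C)Br | starting material
5 | (10-phenyldecyl)magnesium bromide (not isolated) | Br[Mg]CCCCCCCCCCc1ccccc1 | intermediate
6 | 2-methyl-12-phenyldodec-1-ene | C=C(C)CCCCCCCCCCc1ccccc1 | intermediate
7 | 3-methylbut-3-en-1-ol | C=C(C)CCO | starting material
8 | 3-methylbut-3-en-1-yl 2,2-dimethylpropanoate | C=C(C)CCOC(=O)C(C)(C)C | intermediate
9 | rac-3-hydroperoxy-3-methoxybutyl 2,2-dimethylpropanoate | CC(OC)(OO)CCOC(=O)C(C)(C)C | intermediate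
10 | rac-3-methoxy-3-[(triethylsilyl)peroxy]butyl 2,2-dimethylpropanoate | CC(OC)(OO[Si](CC)(CC)CC)CCOC(=O)C(C)(C)C | intermediate
11 | rac-2-[(3S,5S)-3,5-dimethyl-5-(10-phenyldecyl)-1,2-dioxolan-3-yl]ethyl 2,2-dimethylpropanoate (trans; racemic, wanted enantiomer drawn) | C[C@]1(CCCCCCCCCCc2ccccc2)C[C@](C)(CCOC(=O)C(C)(C)C)OO1 | intermediate
12 | rac-2-[(3S,5S)-3,5-dimethyl-5-(10-phenyldecyl)-1,2-dioxolan-3-yl]ethan-1-ol (trans; racemic, wanted enantiomer drawn) | C[C@]1(CCCCCCCCCCc2ccccc2)C[C@](C)(CCO)OO1 | intermediate
13 | rac-2-[(3R,5S)-3,5-dimethyl-5-(10-phenyldecyl)-1,2-dioxolan-3-yl]acetaldehyde (trans; racemic, wanted enantiomer drawn; not isolated) | C[C@]1(CCCCCCCCCCc2ccccc2)C[C@](C)(CC=O)OO1 | intermediate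
14 | rac-2-[(3R,5S)-3,5-dimethyl-5-(10-phenyldecyl)-1,2-dioxolan-3-yl]acetic acid (trans; racemic, wanted enantiomer drawn) | C[C@]1(CCCCCCCCCCc2ccccc2)C[C@](C)(CC(=O)O)OO1 | intermediate
15 | (4S)-4-benzyl-1,3-oxazolidin-2-one | O=C1N[C@@H](Cc2ccccc2)CO1 | starting material
16 | 2,2-dimethylpropanoic rac-[(3R,5S)-3,5-dimethyl-5-(10-phenyldecyl)-1,2-dioxolan-3-yl]acetic anhydride (racemic, wanted enantiomer drawn; not isolated) | C[C@]1(CCCCCCCCCCc2ccccc2)C[C@](C)(CC(=O)OC(=O)C(C)(C)C)OO1 | intermediate
17 | (4S)-4-benzyl-3-{[(3R,5S)-3,5-dimethyl-5-(10-phenyldecyl)-1,2-dioxolan-3-yl]acetyl}-1,3-oxazolidin-2-one | C[C@]1(CCCCCCCCCCc2ccccc2)C[C@](C)(CC(=O)N2[C@@H](Cc3ccccc3)COC2=O)OO1 | intermediate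
18 | 2-[(3R,5S)-3,5-dimethyl-5-(10-phenyldecyl)-1,2-dioxolan-3-yl]ethaneperoxoic acid (not isolated) | C[C@]1(CCCCCCCCCCc2ccccc2)C[C@](C)(CC(=O)OO)OO1 | intermediate
19 | andavadoic acid, 2-[(3R,5S)-3,5-dimethyl-5-(10-phenyldecyl)-1,2-dioxolan-3-yl]acetic acid (single enantiomer) | C[C@]1(CCCCCCCCCCc2ccccc2)C[C@](C)(CC(=O)O)OO1 | target

## Step count and risks

Total: 10 steps. Longest linear sequence: 8 steps (steps 3 to 10, from 7); the alkene branch (steps 1 and 2) joins at step 6.

**Step 6 (key step).** The most likely failure is stereochemical. The ring closure has little facial preference, so a large share of the material may end up cis, and the two nonpolar diastereomeric pivalates may not be resolved cleanly, so that cis material would be carried forward. If instead the oxygenated peroxycarbenium ion proves the weak point, the exchange of roles described under step 4 applies. Fallback: the separation is moved to a stage with a better handle. The unseparated annulation product (11 together with its cis isomer) is methanolysed as in step 7, which gives 12 mixed with the cis alcohol rac-2-[(3R,5S)-3,5-dimethyl-5-(10-phenyldecyl)-1,2-dioxolan-3-yl]ethan-1-ol F1. The mixed alcohols are acylated with 4-nitrobenzoyl chloride and pyridine. The trans ester rac-2-[(3S,5S)-3,5-dimethyl-5-(10-phenyldecyl)-1,2-dioxolan-3-yl]ethyl 4-nitrobenzoate F2 is freed from the cis ester rac-2-[(3R,5S)-3,5-dimethyl-5-(10-phenyldecyl)-1,2-dioxolan-3-yl]ethyl 4-nitrobenzoate F3 by fractional crystallisation, or by normal-phase HPLC, where the π-acidic aroyl group should widen the retention difference. K2CO3 in methanol returns F2 to 12, where the route is rejoined.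

**Step 4.** The hydroperoxy ketal carries an acyloxy group two carbons away and may not survive isolation. It can revert to the ketone with loss of hydrogen peroxide and methanol on concentration or on silica, and that ketone can then lose pivalate by β-elimination. The same arm may also cost the derived peroxycarbenium ion a proton before the alkene arrives in step 6. Fallback: the roles of the partners are exchanged. Alkene 6 is ozonised in methanol to (11-hydroperoxy-11-methoxydodecyl)benzene F4, which is silylated (Et3SiCl, imidazole) to triethyl[(2-methoxy-12-phenyldodecan-2-yl)peroxy]silane F5. F5 is ionised with SnCl4 in the presence of alkene 8. Bonds C4–C5 and O2–C3 then form, and after the same separation the route is rejoined at 11. The peroxycarbenium ion now carries only alkyl groups; the price is that the pivalate arm sits on the cation formed after the C–C bond, where its carbonyl oxygen could intercept it.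

**Step 9.** The two diastereomeric imides may fail to separate, because the stereocentres of the acyl part and of the auxiliary are five bonds apart and the long chain dominates retention. Soft enolisation by Et3N/LiCl is a lesser concern. Fallback: acid 14 is esterified with Me3SiCHN2 in methanol/toluene to methyl rac-2-[(3R,5S)-3,5-dimethyl-5-(10-phenyldecyl)-1,2-dioxolan-3-yl]acetate F6. The enantiomers of F6 are separated by preparative HPLC on a cellulose tris(3,5-dimethylphenylcarbamate) stationary phase. The (3R,5S) enantiomer is saponified (LiOH, THF/H2O, then acid) and the route ends at 19.

**Step 10.** Hydroxide may enolise the imide, so that O2 is expelled from the enolate and the opened hydroperoxide recloses by conjugate addition; this would scramble C3 after it has been sorted. Attack at the ring carbonyl of the auxiliary is a second, lesser risk. Fallback: the imide is bypassed. Acid 14 is treated with the 1-phenylethylamine enantiomer that gives the less soluble salt with the wanted acid. The salt 1-phenylethan-1-aminium [(3R,5S)-3,5-dimethyl-5-(10-phenyldecyl)-1,2-dioxolan-3-yl]acetate F7 is crystallised to constant rotation, and partition between ether and dilute HCl gives 19.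

## Further compounds

F1 | step 6 | rac-2-[(3R,5S)-3,5-dimethyl-5-(10-phenyldecyl)-1,2-dioxolan-3-yl]ethan-1-ol (cis; racemic, one enantiomer drawn) | C[C@]1(CCCCCCCCCCc2ccccc2)C[C@@](C)(CCO)OO1
F2 | step 6 | rac-2-[(3S,5S)-3,5-dimethyl-5-(10-phenyldecyl)-1,2-dioxolan-3-yl]ethyl 4-nitrobenzoate (trans; racemic, wanted enantiomer drawn) | C[C@]1(CCCCCCCCCCc2ccccc2)C[C@](C)(CCOC(=O)c2ccc(cc2)[N+](=O)[O-])OO1
F3 | step 6 | rac-2-[(3R,5S)-3,5-dimethyl-5-(10-phenyldecyl)-1,2-dioxolan-3-yl]ethyl 4-nitrobenzoate (cis; racemic, one enantiomer drawn) | C[C@]1(CCCCCCCCCCc2ccccc2)C[C@@](C)(CCOC(=O)c2ccc(cc2)[N+](=O)[O-])OO1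
F4 | step 4 | (11-hydroperoxy-11-methoxydodecyl)benzene (racemic) | CC(OC)(OO)CCCCCCCCCCc1ccccc1
F5 | step 4 | triethyl[(2-methoxy-12-phenyldodecan-2-yl)peroxy]silane (racemic) | CC(OC)(OO[Si](CC)(CC)CC)CCCCCCCCCCc1ccccc1
F6 | step 9 | methyl rac-2-[(3R,5S)-3,5-dimethyl-5-(10-phenyldecyl)-1,2-dioxolan-3-yl]acetate (racemic, wanted enantiomer drawn) | C[C@]1(CCCCCCCCCCc2ccccc2)C[C@](C)(CC(=O)OC)OO1
F7 | step 10 | 1-phenylethan-1-aminium [(3R,5S)-3,5-dimethyl-5-(10-phenyldecyl)-1,2-dioxolan-3-yl]acetate (one enantiomer of the amine, drawn without its configuration) | C[C@]1(CCCCCCCCCCc2ccccc2)C[C@](C)(CC(=O)[O-])OO1.CC([NH3+])c1ccccc1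
A1 | alternative 1 | 2,2'-[(3S,5S)-3,5-dimethyl-1,2-dioxolane-3,5-diyl]di(ethan-1-ol) | C[C@]1(CCO)C[C@](C)(CCO)OO1
A2 | alternative 1 | bis[(2R)-2-methyloxetan-2-yl]methane | C[C@@]1(CCO1)C[C@@]2(C)CCO2
A3 | alternative 2 | methyl 2-{(3R,5R)-3,5-dimethyl-5-[(1E)-10-phenyldec-1-en-1-yl]-1,2-dioxolan-3-yl}acetate | C[C@]1(/C=C/CCCCCCCCc2ccccc2)C[C@](C)(CC(=O)OC)OO1
A4 | alternative 2 | methyl (3R,5E)-3-hydroperoxy-3,5-dimethyl-15-phenylpentadec-5-enoate | C/C(=C\CCCCCCCCCc1ccccc1)C[C@](C)(CC(=O)OC)OO
A5 | alternative 3 | tert-butyl{2-[(3S,5S)-3,5-dimethyl-5-(10-phenyldecyl)-1,2-dioxolan-3-yl]ethoxy}diphenylsilane | C[C@]1(CCCCCCCCCCc2ccccc2)C[C@](C)(CCO[Si](c2ccccc2)(c2ccccc2)C(C)(C)C)OO1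
A6 | alternative 3 | (3S,5S)-1-{[tert-butyl(diphenyl)silyl]oxy}-3,5-dimethyl-15-phenylpentadecane-3,5-diol | C[C@](O)(CCCCCCCCCCc1ccccc1)C[C@@](C)(O)CCO[Si](c1ccccc1)(c1ccccc1)C(C)(C)C
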